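Marta, who runs this ring closure, and her colleague Jonas dispute whether slow addition pays. Activator turns starting material into activated form, which closes to ring, while protic impurity wastes activator. Activated form may also meet starting material to give open dimer, and ring may reopen.

| setting | blue | violet | amber | alder | cedar | elm |
|---|---|---|---|---|---|---|
| starting material | 0.066 M | 0.066 M | 0.066 M | 0.066 M | 0.066 M (fed, over 30 min) | 0.066 M |
| activator | 0.119 M | 0.17 M | 0.26 M | 0.119 M | 0.119 M | 0.119 M (fed, over 30 min) |
| protic impurity | 0.066 M | 0.066 M | 0.066 M | 0.0660 M | 0.0660 M | 0.0660 M |
| remark | run made earlier | run made earlier | run made earlier | everything together at the start | all else is in the flask from the start; the feed brings no volume worth counting | all else is in the flask from the start; the feed brings no volume worth counting |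
| time |  |  |  | 80 min | 80 min | 80 min |

- blue (time / min: ring / %, starting material / %): 2.50: 1.3, 76.8; 8.00: 8.9, 48.6; 15.0: 15.3, 29.4; 20.0: 16.8, 25.3; 30.0: 15.0, 16.5; 40.0: 16.3, 12.5; 50.0: 15.7, 7.5
- violet (time / min: ring / %, starting material / %): 3.00: 3.6, 63.3; 10.0: 14.2, 28.1; 20.0: 17.6, 12.3; 30.0: 16.5, 7.1; 40.0: 17.3, 2.3; 50.0: 16.8, 3.4; 60.0: 16.4, 2.1
- amber (time / min: ring / %, starting material / %): 10.0: 15.6, 14.4; 20.0: 17.3, 3.0; 30.0: 19.2, 2.7; 40.0: 17.3, 2.4; 50.0: 16.0, 0; 60.0: 17.8, 0.5

(scatter of a reading: 1 percentage point)

- in percentages every species weighs as the starting material in it: one open dimer or idle adduct counts as two
- for ring the idle adduct is counted in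
- the numbers in the tables scatter by 1 percentage point (one standard deviation)
- steps under discussion: activator + protic impurity -> quenched reagent; activated form <-> ring; starting material + ring <-> idle adduct; starting material + activated form -> open dimer; starting material + activator -> activated form
- in an amount of ring, one idle adduct counts as one ring

- which flask leads in amount of ring, in percent of the starting material charged ("all alike" within 1.5 percentage points) (alder / cedar / elm / all alike)
- how much ring is there at the end, in percent of the starting material charged: alder
- how much ring is there at the end, in percent of the starting material charged: cedar
- how much ring is there at the end, in percent of the starting material charged: elm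

Jonas takes the kinetic view: activated form either closes or is captured by starting material, so a low c(starting material) should raise ring and feeding it slowly should pay. His forecast says “Low starting material favours ring.” He names cedar as the leader, with 28% there, 16.5% in alder and 14% in elm.

Marta asks first what the end state must be. She defines the ring share, which is ring over starting material converted at the last reading, and takes its mean over blue, violet and amber: 17.2%. At 10.0 min violet still held 28.1% of its starting material and amber 14.4%, and amber was charged with twice the activator of blue. Yet the last readings give a share of 17.0% in blue and 17.9% in amber. To her this looks like thermodynamic control, a balance between ring and activated form, and in her view the order of feeding should then move ring little. Blue had converted 92.5% by its last reading. Taking that conversion as an assumption for each new flask, her own reckoning is 15.9% of ring in each, so in her estimate all three stand level, and for cedar she differs from Jonas.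

The simulation gives all alike: alder 14.9%, cedar 14.4%, elm 14.6%.

    activator + protic impurity → quenched reagent (k = 0.460 M⁻¹ min⁻¹)
    activated form ⇌ ring (K = 0.240, k = 0.0900 min⁻¹)
    starting material + ring ⇌ idle adduct, settled at all times (K = 28.0 M⁻¹)
    starting material + activated form → open dimer (k = 0.280 M⁻¹ min⁻¹)
    starting material + activator → activated form (k = 0.900 M⁻¹ min⁻¹)

Cedar's ring share comes to 16.1%, against the 17.2% read from the earlier runs. The return of ring to activated form is the main reason that ring stays this low in cedar: with that return taken away, cedar ends with 66.1% of ring instead of 14.4%. Jonas's capture view shows itself in the neighbour of cedar charged with 0.26 M of starting material: there open dimer reaches 40.6% and the ring share is 11.2%.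

All runs are calculated from invented constants; noise was put on by code.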